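The numbers in the tables stem from a simulated flask from invented constants; scatter was added.

I start with a subtraction. If each impurity removes one free catalyst, the theta run works with 1.50 mM of catalyst and the flask with 0.800 mM; no earlier run tests this, so it stays a guess.

- theta: substrate 0.14 M; partner 0.070 M; free catalyst 2.1 mM; impurity 0.60 mM; run made earlier
- flask: substrate 0.14 M; partner 0.0700 M; free catalyst 1.4 mM; impurity 0.60 mM; time 2.5 h

1. time, not beyond 2.5 h, at which the flask holds most target
2. the amount of target, in percent of the substrate charged, at that time
3. earliest time at which at least nineteen twentieths of that best amount are there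
4. latest time at which they still are

- theta (time / min: target / %): 4.00: 17.8; 10.0: 26.9; 20.0: 19.5; 30.0: 16.5

(scatter of a reading: 1 percentage point)

- no earlier run changes the charge of free catalyst; that part of a forecast is a guess

I read the table downward. Target climbs to its highest reading, 26.9% at 10.0 min, then loses 7.4 percentage points and after that a smaller 3 points, which looks like a first-order approach to a plateau. I take the last reading, 16.5%, as that plateau. I take partner as the limiting reagent, so the ceiling is 50.0% of the substrate, and the theta plateau is a share 33.0% of it.

Let x be the target above that plateau line, fed at rate r and relaxing at rate λ. Then dx/dt = r − λx integrates to an exponential climb towards r/λ. If r follows working catalyst and λ does not, which I assume, one number carries over: 9.71, the overshoot per working catalyst, meaning molar target above the plateau for each catalyst at work.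

For the flask this gives an overshoot of 5.55%, so a best of 22.0%, near 0.313 h on the slowed clock.

The forecast gives 26.5% at 0.27 h, open 0.22 h, shut 0.33 h, reasoning “The height should stay near 27%”, a height above mine.

The flask gives 22.7% at 0.292 h, open 0.219 h, shut 0.373 h.

    catalyst intermediate A → catalyst intermediate B (k = 0.340 s⁻¹)
    free catalyst + impurity → spent catalyst (k = 150 M⁻¹ s⁻¹)
    catalyst intermediate C ⇌ free catalyst + target (K = 9.80 M, k = 0.390 s⁻¹)
    substrate + catalyst intermediate B → catalyst intermediate C (k = 2.50 M⁻¹ s⁻¹)
    partner + free catalyst → catalyst intermediate A (k = 8.80 M⁻¹ s⁻¹)
    target ⇌ isomer of the product (K = 1.80, k = 0.00200 s⁻¹)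

The flask's best stands 4.8 points above the 17.9% of target at 2.50 h, which is 8.56 per working catalyst against 9.71 from the theta readings. In the flask, the half-life of target by its forward step into isomer of the product alone, 0.096 h, is shorter than the half-life of partner by its step with free catalyst, 0.11 h at 0.126 h, and short against 2.5 h.

For a neighbour flask like this one but with 0.24 M of substrate, the ceiling is 29.2%, the plateau 9.63% and the overshoot 3.24%, so I expect 12.9%. The computed best of that neighbour flask is 13.9%, and its target ends at 10.4%.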